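The route rests on cutting the two aryl–carbon bonds at the neighbouring methines C3 and C4 of pyran ring C: C3 carries ring B, C4 carries benzo ring A (through C4a) and ring D. A palladium-catalysed conjunctive coupling adds ring B (migrating from boron to C3) and ring A (from an aryl triflate to C4) anti across an (E)-β-aryl alkenylboron ate complex, so both bonds and both stereocentres arise in one operation and boron stays on C3 as the handle for C2. The precursor is the (E)-2-arylethenyl boronic ester of ring D, already carrying the (R)-chroman and esterified with the hindered mac diol in place of pinacol to suppress direct Suzuki coupling.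

Key step: step 20

Assumption: the target is read as (3R,4S) in ring C (3,4-trans) and (3R) in the second chroman; the ligand antipodes named in steps 8 and 20 are assigned by analogy with simpler substrates, and whichever antipode delivers the stated configuration is the one to be used.

Shorthand in names: ArB = 3-(benzyloxy)-2,4-dimethoxyphenyl; ArA = 4-(benzyloxy)-2-(methoxymethoxy)phenyl; ArD = 4-(benzyloxy)-2-[(3R)-7-(benzyloxy)chroman-3-yl]-6-methoxyphenyl; Bpin = pinacol boronic ester; B(mac) = boronic ester of cis-1,2-dimethyl-1,2-dihydroacenaphthylene-1,2-diol (17); Bn = benzyl; MOM = methoxymethyl.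

**Ring D triflate**

Step 1
Reactants: 1 methyl 2,4,6-trihydroxybenzoate
Product: 2 methyl 4-(benzyloxy)-2,6-dihydroxybenzoate
Conditions: BnBr (1.0 equiv), K2CO3 (1.1 equiv), DMF, 0 °C to rt
Reagents that add atoms: benzyl bromide, BrCc1ccccc1
Why: Williamson etherification; the 4-OH is the only hydroxyl not held in a hydrogen bond to the ester carbonyl, so it should be benzylated first when one equivalent of halide is used.

Step 2
Reactants: 2 methyl 4-(benzyloxy)-2,6-dihydroxybenzoate
Product: 3 methyl 4-(benzyloxy)-2-hydroxy-6-methoxybenzoate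
Conditions: MeI (1.05 equiv), K2CO3 (1.1 equiv), acetone, rt
Reagents that add atoms: iodomethane, CI
Why: Williamson O-methylation; the two hydroxyls are equivalent by symmetry, so only one mono-ether can form, and the remaining chelated hydroxyl should react much more slowly.

Step 3
Reactants: 3 methyl 4-(benzyloxy)-2-hydroxy-6-methoxybenzoate
Product: 4 methyl 4-(benzyloxy)-2-methoxy-6-[(trifluoromethanesulfonyl)oxy]benzoate
Conditions: Tf2O, pyridine, CH2Cl2, 0 °C
Reagents that add atoms: trifluoromethanesulfonic anhydride, O=S(=O)(OS(=O)(=O)C(F)(F)F)C(F)(F)F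
Why: O-sulfonylation of the only free phenol gives the aryl triflate that serves as the cross-coupling electrophile.

**Second chroman and ring D alkenyl boronate**

Step 4
Reactants: 5 7-hydroxychroman-4-one
Product: 6 7-(benzyloxy)chroman-4-one
Conditions: BnBr, K2CO3, DMF, rt
Reagents that add atoms: benzyl bromide, BrCc1ccccc1
Why: Williamson etherification of the single phenol.

Step 5
Reactants: 6 7-(benzyloxy)chroman-4-one
Product: 7 7-(benzyloxy)-3-bromochroman-4-one (racemic)
Conditions: CuBr2 (2 equiv), EtOAc/CHCl3, reflux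
Reagents that add atoms: copper dibromide CuBr2, [Cu+2].[Br-].[Br-]
Why: α-Bromination of the ketone through its enol by CuBr2, which leaves the acyl-deactivated arene alone; the racemic stereocentre is destroyed in step 6.

Step 6
Reactants: 7 7-(benzyloxy)-3-bromochroman-4-one
Product: 9 7-(benzyloxy)-3-bromo-2H-chromene, via bromohydrin 8 (not isolated)
Conditions: NaBH4, MeOH/THF, 0 °C; aqueous work-up, crude taken on; TsOH·H2O (cat.), toluene, 80 °C
Reagents that add atoms: none
Why: Hydride reduction of the ketone and acid-catalysed E1 dehydration through the C4 benzylic cation, which the ring oxygen and the para benzyloxy group stabilise, should give the alkenyl bromide.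

Step 7
Reactants: 9 7-(benzyloxy)-3-bromo-2H-chromene; 4 methyl 4-(benzyloxy)-2-methoxy-6-[(trifluoromethanesulfonyl)oxy]benzoate
Product: 11 methyl 4-(benzyloxy)-2-[7-(benzyloxy)-2H-chromen-3-yl]-6-methoxybenzoate, via chromenyl pinacol boronate 10 (not isolated)
Conditions: B2pin2, Pd(dppf)Cl2 (3 mol%), KOAc, 1,4-dioxane, 80 °C; then 4, aq. K3PO4, 80 °C
Reagents that add atoms: bis(pinacolato)diboron, CC1(C)OB(OC1(C)C)B1OC(C)(C)C(C)(C)O1 (supplies the Bpin group of intermediate 10 only; none of its atoms remain in 11)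
Why: Miyaura borylation of the alkenyl bromide and Suzuki–Miyaura coupling with the ester-activated aryl triflate in one pot join C3 of the chromene to ring D.

Step 8
Reactants: 11 methyl 4-(benzyloxy)-2-[7-(benzyloxy)-2H-chromen-3-yl]-6-methoxybenzoate
Product: 12 methyl 4-(benzyloxy)-2-[(3R)-7-(benzyloxy)chroman-3-yl]-6-methoxybenzoate
Conditions: H2 (50 bar), [Ir(cod)((S)-tBu-PHOX)]BArF (2 mol%; tBu-PHOX = 4-tert-butyl-2-[2-(diphenylphosphino)phenyl]-4,5-dihydrooxazole, BArF = tetrakis[3,5-bis(trifluoromethyl)phenyl]borate), CH2Cl2, rt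
Reagents that add atoms: none
Why: Iridium-catalysed asymmetric hydrogenation of the trisubstituted styrene-type alkene of a 3-aryl-2H-chromene, in which the chiral P,N ligand selects the alkene face and so sets C3 of the second chroman as R; an ester is carried here instead of an aldehyde because it cannot be decarbonylated or hydroacylated by the catalyst, and benzyl ethers are inert to it.

Step 9
Reactants: 12 methyl 4-(benzyloxy)-2-[(3R)-7-(benzyloxy)chroman-3-yl]-6-methoxybenzoate
Product: 13 {4-(benzyloxy)-2-[(3R)-7-(benzyloxy)chroman-3-yl]-6-methoxyphenyl}methanol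
Conditions: LiAlH4, THF, 0 °C to rt
Reagents that add atoms: none
Why: Hydride reduction of the methyl ester to the benzylic alcohol; the ethers are untouched and the stereocentre is not enolisable.

Step 10
Reactants: 13 {4-(benzyloxy)-2-[(3R)-7-(benzyloxy)chroman-3-yl]-6-methoxyphenyl}methanol
Product: 14 4-(benzyloxy)-2-[(3R)-7-(benzyloxy)chroman-3-yl]-6-methoxybenzaldehyde
Conditions: MnO2 (excess), CH2Cl2, rt
Reagents that add atoms: none
Why: Selective oxidation of the electron-rich benzylic alcohol to the aldehyde without over-oxidation.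

Step 11
Reactants: 14 4-(benzyloxy)-2-[(3R)-7-(benzyloxy)chroman-3-yl]-6-methoxybenzaldehyde
Product: 15 (E)-2-ArD-ethenyl Bpin
Conditions: CH2(Bpin)2, LiTMP, THF, 0 °C; then 14, −78 °C to rt
Reagents that add atoms: bis[(pinacolato)boryl]methane, CC1(C)OB(CB2OC(C)(C)C(C)(C)O2)OC1(C)C
Why: Boron-Wittig olefination: the lithiated geminal bis(boronate) adds to the aldehyde and syn elimination of a boron–oxygen unit gives the alkenyl boronate, the (E) geometry being the one favoured for aryl aldehydes.

Step 12
Reactants: 16 acenaphthoquinone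
Product: 17 cis-1,2-dimethyl-1,2-dihydroacenaphthylene-1,2-diol (mac diol, meso)
Conditions: Al(CH3)3 (excess), toluene, 0 °C to rt; recrystallisation
Reagents that add atoms: trimethylaluminium, C[Al](C)C
Why: Twofold 1,2-addition of methyl to the diketone, the second methyl entering anti to the bulky aluminium alkoxide so that both hydroxyls should end up on one face (cis), which crystallisation purifies.

Step 13
Reactants: 15 (E)-2-ArD-ethenyl Bpin; 17 mac diol
Product: 19 (E)-2-ArD-ethenyl B(mac), via alkenylboronic acid 18 (not isolated)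
Conditions: NaIO4, NH4OAc, acetone/H2O, rt; extraction, crude taken on; 17, MgSO4, CH2Cl2, rt
Reagents that add atoms: water, O (supplies the two hydroxyls of intermediate 18 only; the product takes its diol from 17)
Why: Periodate cleavage of the liberated pinacol drives hydrolysis of the pinacol ester, and the boronic acid condenses with the cis diol to the hindered five-membered mac ester without touching the alkene geometry.

**Ring B bromide**

Step 14
Reactants: 20 2,6-dimethoxyphenol
Product: 21 2-(benzyloxy)-1,3-dimethoxybenzene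
Conditions: BnBr, K2CO3, DMF, rt
Reagents that add atoms: benzyl bromide, BrCc1ccccc1
Why: Williamson etherification of the single phenol.

Step 15
Reactants: 21 2-(benzyloxy)-1,3-dimethoxybenzene
Product: 22 3-(benzyloxy)-1-bromo-2,4-dimethoxybenzene
Conditions: NBS, MeCN, 0 °C to rt
Reagents that add atoms: N-bromosuccinimide, O=C1CCC(=O)N1Br
Why: Electrophilic aromatic bromination at C4, ortho to one methoxy and para to the other; the central benzyloxy group is flanked on both sides and twisted out of conjugation, so it directs less, as in 1,2,3-trimethoxybenzene.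

**Ring A triflate**

Step 16
Reactants: 23 2,4-dihydroxybenzaldehyde
Product: 24 4-(benzyloxy)-2-hydroxybenzaldehyde
Conditions: BnBr (1.0 equiv), NaHCO3, MeCN, reflux
Reagents that add atoms: benzyl bromide, BrCc1ccccc1
Why: Williamson etherification under weak base alkylates only the 4-OH, the 2-OH being held in a hydrogen bond to the formyl group.

Step 17
Reactants: 24 4-(benzyloxy)-2-hydroxybenzaldehyde
Product: 25 4-(benzyloxy)-2-(methoxymethoxy)benzaldehyde
Conditions: MOMCl, i-Pr2NEt, CH2Cl2, 0 °C to rt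
Reagents that add atoms: chloromethyl methyl ether, COCCl
Why: Protection of the remaining phenol as its methoxymethyl acetal, the one oxygen protecting group that can later be removed without touching benzyl ethers.

Step 18
Reactants: 25 4-(benzyloxy)-2-(methoxymethoxy)benzaldehyde
Product: 27 4-(benzyloxy)-2-(methoxymethoxy)phenol, via aryl formate 26 (not isolated)
Conditions: mCPBA, NaHCO3, CH2Cl2, rt; then K2CO3, MeOH, rt
Reagents that add atoms: 3-chloroperoxybenzoic acid, OOC(=O)c1cccc(Cl)c1
Why: Baeyer–Villiger (Dakin-type) oxidation in which the electron-rich aryl group migrates to oxygen, followed by methanolysis of the formate; the bicarbonate buffer protects the acetal.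

Step 19
Reactants: 27 4-(benzyloxy)-2-(methoxymethoxy)phenol
Product: 28 4-(benzyloxy)-2-(methoxymethoxy)phenyl trifluoromethanesulfonate
Conditions: PhNTf2, Cs2CO3, DMF, rt
Reagents that add atoms: N-phenylbis(trifluoromethanesulfonimide), O=S(=O)(N(c1ccccc1)S(=O)(=O)C(F)(F)F)C(F)(F)F
Why: Mild O-triflation of the phenoxide that leaves the acid-sensitive methoxymethyl acetal intact.

**Key step and completion**

Step 20
Reactants: 22 3-(benzyloxy)-1-bromo-2,4-dimethoxybenzene; 19 (E)-2-ArD-ethenyl B(mac); 28 4-(benzyloxy)-2-(methoxymethoxy)phenyl trifluoromethanesulfonate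
Product: 31 (1R,2S)-1-ArB-2-ArA-2-ArD-ethyl B(mac), via aryllithium 29 (not isolated), via lithium boronate complex 30 (not isolated)
Conditions: 22, t-BuLi (2.0 equiv), Et2O, −78 °C; 19, THF, −78 °C to rt; then 28 (1.2 equiv), Pd(OAc)2 (5 mol%), (Sp,Sp)-MandyPhos [(Sp,Sp)-1,1'-bis[bis(4-methoxy-3,5-dimethylphenyl)phosphino]-2,2'-bis[(R)-α-(dimethylamino)benzyl]ferrocene] (6 mol%), KOTf (2 equiv), THF, 60 °C
Reagents that add atoms: tert-butyllithium, [Li]C(C)(C)C (supplies the lithium of intermediates 29 and 30 only; none of its atoms remain in 31)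
Why: Zerovalent palladium inserts into the C–OTf bond of 28, and the resulting cationic arylpalladium triflate (divalent palladium) binds the alkene of the four-coordinate boronate 30 and triggers a 1,2-metallate shift in which ring B moves from boron to the boron-bearing carbon (future C3) anti-periplanar to palladium arriving at the benzylic carbon (future C4); reductive elimination with retention then joins C4 to C4a of ring A. This is the palladium-catalysed conjunctive cross-coupling of alkenylboron ate complexes, which in its mac-ester form extends to β-substituted, including β-aryl, alkenyl boronates with aryl triflates. No ring is closed. The configuration at C4 is set by the chiral bisphosphine, which chooses the alkene face that palladium binds, and the configuration at C3 follows from it because migration is anti and the alkene is (E), so the (1R,2S) diastereomer, the precursor of the 3,4-trans chroman, should result, the distant (R)-chroman centre being too remote to override the ligand. The step needs the metallate shift to win over direct transmetallation (plain Suzuki coupling) and needs ring B to land only on C3: the first is secured by the hindered mac ester, the non-coordinating triflate and KOTf, which removes the bromide left by the bromine–lithium exchange, the second by the mechanism, since the migrating group can only move to the carbon attached to boron.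

Step 21
Reactants: 31 (1R,2S)-1-ArB-2-ArA-2-ArD-ethyl B(mac)
Product: 33 (2R,3S)-2-ArB-3-ArA-3-ArD-propan-1-ol, via homologated boronate 32 (not isolated)
Conditions: BrCH2Cl, n-BuLi, THF, −78 °C to rt; then NaOH aq., H2O2, 0 °C to rt
Reagents that add atoms: bromochloromethane, ClCBr (the CH2 that becomes C2); hydrogen peroxide, OO (the hydroxyl oxygen)
Why: Matteson homologation: chloromethyllithium formed in situ adds to boron and the secondary alkyl group migrates to the carbenoid carbon with retention at C3, expelling chloride, after which the primary C–B bond is oxidised to the alcohol.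

Step 22
Reactants: 33 (2R,3S)-2-ArB-3-ArA-3-ArD-propan-1-ol
Product: 34 (2R,3S)-3-[4-(benzyloxy)-2-hydroxyphenyl]-2-ArB-3-ArD-propan-1-ol
Conditions: HCl (cat.), MeOH/THF, 45 °C
Reagents that add atoms: none
Why: Acid-catalysed methanolysis of the aryl methoxymethyl acetal; benzyl and methyl ethers are stable and neither stereocentre has an ionisable or enolisable position.

Step 23
Reactants: 34 (2R,3S)-3-[4-(benzyloxy)-2-hydroxyphenyl]-2-ArB-3-ArD-propan-1-ol
Product: 35 (3R,4S)-7-(benzyloxy)-3-ArB-4-ArD-chroman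
Conditions: PPh3, DIAD, THF, 0 °C to rt
Reagents that add atoms: none
Why: Intramolecular Mitsunobu etherification in which the ring A phenol displaces the activated primary hydroxyl (SN2 at C2, six-membered ring) and closes the O1–C2 bond of pyran ring C without touching C3 or C4, so the 3,4-trans relationship is kept.

Step 24
Reactants: 35 (3R,4S)-7-(benzyloxy)-3-ArB-4-ArD-chroman
Product: 36 (3R,4S)-3-(3-hydroxy-2,4-dimethoxyphenyl)-4-{4-hydroxy-2-[(3R)-7-hydroxychroman-3-yl]-6-methoxyphenyl}chroman-7-ol (target)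
Conditions: H2 (1 atm), Pd/C (10%), EtOAc/MeOH, rt
Reagents that add atoms: none
Why: Hydrogenolysis of the four benzyl ethers over Pd/C; the methyl ethers, the two chroman C–O bonds (not benzylic) and the three stereocentres are untouched.

**Compound list**

1 | methyl 2,4,6-trihydroxybenzoate | COC(=O)c1c(O)cc(O)cc1O | starting material
2 | methyl 4-(benzyloxy)-2,6-dihydroxybenzoate | COC(=O)c1c(O)cc(OCc2ccccc2)cc1O | intermediate
3 | methyl 4-(benzyloxy)-2-hydroxy-6-methoxybenzoate | COC(=O)c1c(OC)cc(OCc2ccccc2)cc1O | intermediate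
4 | methyl 4-(benzyloxy)-2-methoxy-6-[(trifluoromethanesulfonyl)oxy]benzoate | COC(=O)c1c(OC)cc(OCc2ccccc2)cc1OS(=O)(=O)C(F)(F)F | intermediate
5 | 7-hydroxychroman-4-one | O=C1CCOc2cc(O)ccc12 | starting material
6 | 7-(benzyloxy)chroman-4-one | O=C1CCOc2cc(OCc3ccccc3)ccc12 | intermediate
7 | 7-(benzyloxy)-3-bromochroman-4-one (racemic) | O=C1C(Br)COc2cc(OCc3ccccc3)ccc12 | intermediate
8 | 7-(benzyloxy)-3-bromochroman-4-ol (racemic mixture of diastereomers) | OC1C(Br)COc2cc(OCc3ccccc3)ccc12 | intermediate
9 | 7-(benzyloxy)-3-bromo-2H-chromene | BrC1=Cc2ccc(OCc3ccccc3)cc2OC1 | intermediate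
10 | 2-[7-(benzyloxy)-2H-chromen-3-yl]-4,4,5,5-tetramethyl-1,3,2-dioxaborolane | CC1(C)OB(OC1(C)C)C1=Cc2ccc(OCc3ccccc3)cc2OC1 | intermediate
11 | methyl 4-(benzyloxy)-2-[7-(benzyloxy)-2H-chromen-3-yl]-6-methoxybenzoate | COC(=O)c1c(OC)cc(OCc2ccccc2)cc1C1=Cc2ccc(OCc3ccccc3)cc2OC1 | intermediate
12 | methyl 4-(benzyloxy)-2-[(3R)-7-(benzyloxy)chroman-3-yl]-6-methoxybenzoate | COC(=O)c1c(OC)cc(OCc2ccccc2)cc1[C@@H]1COc2cc(OCc3ccccc3)ccc2C1 | intermediate
13 | {4-(benzyloxy)-2-[(3R)-7-(benzyloxy)chroman-3-yl]-6-methoxyphenyl}methanol | OCc1c(OC)cc(OCc2ccccc2)cc1[C@@H]1COc2cc(OCc3ccccc3)ccc2C1 | intermediate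
14 | 4-(benzyloxy)-2-[(3R)-7-(benzyloxy)chroman-3-yl]-6-methoxybenzaldehyde | O=Cc1c(OC)cc(OCc2ccccc2)cc1[C@@H]1COc2cc(OCc3ccccc3)ccc2C1 | intermediate
15 | 2-[(E)-2-ArD-ethenyl]-4,4,5,5-tetramethyl-1,3,2-dioxaborolane | CC1(C)OB(/C=C/c2c(OC)cc(OCc3ccccc3)cc2[C@@H]2COc3cc(OCc4ccccc4)ccc3C2)OC1(C)C | intermediate
16 | acenaphthoquinone (acenaphthylene-1,2-dione) | O=C1C(=O)c2cccc3cccc1c23 | starting material
17 | cis-1,2-dimethyl-1,2-dihydroacenaphthylene-1,2-diol (mac diol, meso) | C[C@@]1(O)c2cccc3cccc(c23)[C@]1(C)O | intermediate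
18 | [(E)-2-ArD-ethenyl]boronic acid | OB(O)/C=C/c1c(OC)cc(OCc2ccccc2)cc1[C@@H]1COc2cc(OCc3ccccc3)ccc2C1 | intermediate
19 | (E)-2-ArD-ethenyl B(mac) (boronic ester of 17) | COc1cc(OCc2ccccc2)cc([C@@H]2COc3cc(OCc4ccccc4)ccc3C2)c1/C=C/B1O[C@]2(C)c3cccc4cccc(c34)[C@]2(C)O1 | intermediate
20 | 2,6-dimethoxyphenol | COc1cccc(OC)c1O | starting material
21 | 2-(benzyloxy)-1,3-dimethoxybenzene | COc1cccc(OC)c1OCc1ccccc1 | intermediate
22 | 3-(benzyloxy)-1-bromo-2,4-dimethoxybenzene | COc1ccc(Br)c(OC)c1OCc1ccccc1 | intermediate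
23 | 2,4-dihydroxybenzaldehyde | O=Cc1ccc(O)cc1O | starting material
24 | 4-(benzyloxy)-2-hydroxybenzaldehyde | O=Cc1ccc(OCc2ccccc2)cc1O | intermediate
25 | 4-(benzyloxy)-2-(methoxymethoxy)benzaldehyde | COCOc1cc(OCc2ccccc2)ccc1C=O | intermediate
26 | 4-(benzyloxy)-2-(methoxymethoxy)phenyl formate | COCOc1cc(OCc2ccccc2)ccc1OC=O | intermediate
27 | 4-(benzyloxy)-2-(methoxymethoxy)phenol | COCOc1cc(OCc2ccccc2)ccc1O | intermediate
28 | 4-(benzyloxy)-2-(methoxymethoxy)phenyl trifluoromethanesulfonate | COCOc1cc(OCc2ccccc2)ccc1OS(=O)(=O)C(F)(F)F | intermediate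
29 | [3-(benzyloxy)-2,4-dimethoxyphenyl]lithium | [Li]c1ccc(OC)c(OCc2ccccc2)c1OC | intermediate
30 | lithium ArB[(E)-2-ArD-ethenyl]borate of mac diol (four-coordinate boron, either configuration at boron) | [Li+].COc1ccc([B-]2(/C=C/c3c(OC)cc(OCc4ccccc4)cc3[C@@H]3COc4cc(OCc5ccccc5)ccc4C3)O[C@]3(C)c4cccc5cccc(c45)[C@]3(C)O2)c(OC)c1OCc1ccccc1 | intermediate
31 | (1R,2S)-1-ArB-2-ArA-2-ArD-ethyl B(mac) | COc1ccc([C@H](B2O[C@]3(C)c4cccc5cccc(c45)[C@]3(C)O2)[C@@H](c2ccc(OCc3ccccc3)cc2OCOC)c2c(OC)cc(OCc3ccccc3)cc2[C@@H]2COc3cc(OCc4ccccc4)ccc3C2)c(OC)c1OCc1ccccc1 | intermediate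
32 | (2R,3S)-2-ArB-3-ArA-3-ArD-propyl B(mac) | COc1ccc([C@H](CB2O[C@]3(C)c4cccc5cccc(c45)[C@]3(C)O2)[C@@H](c2ccc(OCc3ccccc3)cc2OCOC)c2c(OC)cc(OCc3ccccc3)cc2[C@@H]2COc3cc(OCc4ccccc4)ccc3C2)c(OC)c1OCc1ccccc1 | intermediate
33 | (2R,3S)-2-ArB-3-ArA-3-ArD-propan-1-ol | COc1ccc([C@H](CO)[C@@H](c2ccc(OCc3ccccc3)cc2OCOC)c2c(OC)cc(OCc3ccccc3)cc2[C@@H]2COc3cc(OCc4ccccc4)ccc3C2)c(OC)c1OCc1ccccc1 | intermediate
34 | (2R,3S)-3-[4-(benzyloxy)-2-hydroxyphenyl]-2-ArB-3-ArD-propan-1-ol | COc1ccc([C@H](CO)[C@@H](c2ccc(OCc3ccccc3)cc2O)c2c(OC)cc(OCc3ccccc3)cc2[C@@H]2COc3cc(OCc4ccccc4)ccc3C2)c(OC)c1OCc1ccccc1 | intermediate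
35 | (3R,4S)-7-(benzyloxy)-3-ArB-4-ArD-chroman | COc1ccc([C@@H]2COc3cc(OCc4ccccc4)ccc3[C@H]2c2c(OC)cc(OCc3ccccc3)cc2[C@@H]2COc3cc(OCc4ccccc4)ccc3C2)c(OC)c1OCc1ccccc1 | intermediate
36 | (3R,4S)-3-(3-hydroxy-2,4-dimethoxyphenyl)-4-{4-hydroxy-2-[(3R)-7-hydroxychroman-3-yl]-6-methoxyphenyl}chroman-7-ol | COc1ccc([C@@H]2COc3cc(O)ccc3[C@H]2c2c(OC)cc(O)cc2[C@@H]2COc3cc(O)ccc3C2)c(OC)c1O | target

Total step count: 24. Longest linear sequence: 14 steps (steps 1–3, 7–11, 13, 20–24).

**Steps most likely to fail**

1. Step 20. Direct transmetallation of an organic group from the ate complex to palladium may outrun the metallate shift, or palladium may bind the crowded alkene carbon (flanked by two ortho substituents) too slowly; imperfect face selection would also lower diastereomeric purity. The fallback sets out from aldehyde 14, draws on triflate 28 and bromide 22, and returns at alcohol 33. Horner–Wadsworth–Emmons olefination of 14 with triethyl phosphonoacetate (NaH, THF) should give ethyl (E)-3-ArD-prop-2-enoate F1. Miyaura borylation of 28 (B2pin2, Pd(dppf)Cl2, KOAc, dioxane) gives 2-ArA-4,4,5,5-tetramethyl-1,3,2-dioxaborolane F2. Rhodium-catalysed asymmetric 1,4-addition of F2 to F1 ([Rh(OH)(cod)]2, the BINAP antipode that gives S, KOH, dioxane/H2O) sets C4 in ethyl (3S)-3-ArA-3-ArD-propanoate F3. Palladium-catalysed α-arylation of the lithium enolate of F3 with 22 (LiHMDS, Pd(dba)2, P(t-Bu)3, toluene) places ring B on C3 and gives ethyl (2R,3S)-2-ArB-3-ArA-3-ArD-propanoate F4, separated from its C2 epimer, which can be recycled by base equilibration. LiAlH4 reduction of F4 then gives 33.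

2. Step 21. The short-lived carbenoid may be captured incompletely by the crowded secondary mac boronate, so that unchanged boronate is oxidised to the secondary alcohol in the second stage. The fallback sets out from 31 and returns at 33. Vinyllithium, which is stable at room temperature and can be used in excess, adds to boron; iodine and then NaOMe (Zweifel olefination, retention at C3) give (3R,4S)-3-ArB-4-ArA-4-ArD-but-1-ene F5. Oxidative cleavage of the terminal alkene (OsO4 cat., NaIO4, 2,6-lutidine, dioxane/H2O) gives (2R,3S)-2-ArB-3-ArA-3-ArD-propanal F6, which is reduced at once with NaBH4 to 33 before the α-aryl aldehyde can epimerise.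

3. Step 8. Face selection at the alkene bearing the ortho-substituted aryl group may be insufficient, which would lower the enantiomeric purity of the second chroman and produce diastereomers after step 20. The fallback sets out from 11 and returns at 12. Hydrogenation with the achiral catalyst [Ir(cod)(PCy3)(py)]PF6 (H2, CH2Cl2) gives racemic methyl 4-(benzyloxy)-2-[7-(benzyloxy)chroman-3-yl]-6-methoxybenzoate F7, which is resolved by preparative chromatography on a chiral stationary phase (amylose or cellulose carbamate) to give 12.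

**Further compounds**

F1 | step 20 | ethyl (E)-3-{4-(benzyloxy)-2-[(3R)-7-(benzyloxy)chroman-3-yl]-6-methoxyphenyl}prop-2-enoate | CCOC(=O)/C=C/c1c(OC)cc(OCc2ccccc2)cc1[C@@H]1COc2cc(OCc3ccccc3)ccc2C1
F2 | step 20 | 2-[4-(benzyloxy)-2-(methoxymethoxy)phenyl]-4,4,5,5-tetramethyl-1,3,2-dioxaborolane | COCOc1cc(OCc2ccccc2)ccc1B1OC(C)(C)C(C)(C)O1
F3 | step 20 | ethyl (3S)-3-ArA-3-ArD-propanoate | CCOC(=O)C[C@@H](c1ccc(OCc2ccccc2)cc1OCOC)c1c(OC)cc(OCc2ccccc2)cc1[C@@H]1COc2cc(OCc3ccccc3)ccc2C1
F4 | step 20 | ethyl (2R,3S)-2-ArB-3-ArA-3-ArD-propanoate | CCOC(=O)[C@@H](c1ccc(OC)c(OCc2ccccc2)c1OC)[C@@H](c1ccc(OCc2ccccc2)cc1OCOC)c1c(OC)cc(OCc2ccccc2)cc1[C@@H]1COc2cc(OCc3ccccc3)ccc2C1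
F5 | step 21 | (3R,4S)-3-ArB-4-ArA-4-ArD-but-1-ene | COc1ccc([C@H](C=C)[C@@H](c2ccc(OCc3ccccc3)cc2OCOC)c2c(OC)cc(OCc3ccccc3)cc2[C@@H]2COc3cc(OCc4ccccc4)ccc3C2)c(OC)c1OCc1ccccc1
F6 | step 21 | (2R,3S)-2-ArB-3-ArA-3-ArD-propanal | COc1ccc([C@H](C=O)[C@@H](c2ccc(OCc3ccccc3)cc2OCOC)c2c(OC)cc(OCc3ccccc3)cc2[C@@H]2COc3cc(OCc4ccccc4)ccc3C2)c(OC)c1OCc1ccccc1
F7 | step 8 | racemic methyl 4-(benzyloxy)-2-[7-(benzyloxy)chroman-3-yl]-6-methoxybenzoate | COC(=O)c1c(OC)cc(OCc2ccccc2)cc1C1COc2cc(OCc3ccccc3)ccc2C1
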